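- Start from late times: once the enzyme has had long enough, what can a flask still hand over as target? These flasks differ in free enzyme, and you read them at 50 min.

| setting | north-west | north-east | blue | grey | red | amber | ochre | green |
|---|---|---|---|---|---|---|---|---|
| starting material | 0.10 M | 0.10 M | 0.10 M | 0.10 M | 0.10 M | 0.10 M | 0.10 M | 0.10 M |
| second substrate | 0.25 M | 0.25 M | 0.250 M | 0.250 M | 0.250 M | 0.250 M | 0.250 M | 0.250 M |
| protic impurity | 0.030 M | 0.030 M | 0.0300 M | 0.0300 M | 0.0300 M | 0.0300 M | 0.0300 M | 0.0300 M |
| free enzyme | 0.017 mM | 0.18 mM | 0.15 mM | 0.20 mM | 0.30 mM | 0.025 mM | 0.050 mM | 0.10 mM |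
| remark | run made earlier | run made earlier |  |  |  |  |  |  |
| time |  |  | 50 min | 50 min | 50 min | 50 min | 50 min | 50 min |

| run | time / min | target / % | starting material / % |
|---|---|---|---|
| north-west | 1.33 | 0.9 | 71.6 |
| north-west | 4.00 | 0.8 | 69.9 |
| north-west | 8.00 | 2.2 | 69.6 |
| north-west | 10.0 | 1.5 | 67.7 |
| north-west | 15.0 | 2.6 | 66.2 |
| north-west | 20.0 | 4.2 | 64.3 |
| north-west | 25.0 | 3.1 | 64.7 |
| north-east | 2.00 | 3.7 | 64.1 |
| north-east | 3.00 | 5.6 | 64.3 |
| north-east | 5.00 | 10.7 | 58.6 |
| north-east | 8.00 | 17.4 | 53.9 |
| north-east | 10.0 | 21.0 | 49.6 |
| north-east | 15.0 | 26.4 | 44.7 |
| north-east | 25.0 | 37.2 | 32.8 |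

(standard deviation of a reading: 1 percentage point)



1. all flasks from highest to lowest amount of target, in percent of the starting material charged, at 50 min (blue / grey / red / amber / ochre / green)
2. the amount of target, in percent of the starting material charged of the flask you put first, at 50 min
3. the amount of target, in percent of the starting material charged of the flask you put last, at 50 min

- Write the balance of the starting material, the limiting reagent against the second substrate. The protic impurity amounts to 30.0 % of that charge, and if it takes starting material one for one, 70.0 % remains. Call this remainder, one minus the impurity as a fraction of the charge, the usable share.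
- You can test this on the north-east run, where target plus starting material come to 70.0 % at 25.0 min.
- The first extreme is a flask with ample enzyme, where target simply reaches the usable share. The second is a flask with so little enzyme that the pool hardly falls, and target climbs in a straight line.
- To place the flasks between these, read a clock from the north-east run. Its pool falls from the usable share to 32.8 % in 25.0 min, which gives 0.0303 min⁻¹ at 0.18 mM. Scale this with enzyme, since the early target rates of the two runs stand 12.3 to one against 10.6 to one in enzyme.
- For red, the straight line reaches 177 %, more than the usable share, so red must bend under that ceiling. For amber it reaches 14.7 %, well below the ceiling, so amber stays near its line.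
- Letting the pool decay, I reckon 64.4 % for red, first with the most enzyme. For amber, last with the least, I reckon 13.3 %.
- The forecast gives the same order, red > grey > blue > green > ochre > amber, and sits a little below my figures with 60 % and 12 %, holding that “only about 70% is available to become target”.
- The flasks give red > grey > blue > green > ochre > amber, with 64.7 % in red and 13.2 % in amber.

    starting material + free enzyme ⇌ first complex (K = 17.0 M⁻¹, k = 53.5 M⁻¹ s⁻¹)
    first complex ⇌ loaded enzyme + first product (K = 0.0830 M, k = 20.8 s⁻¹)
    second substrate + loaded enzyme ⇌ second complex (K = 1.40 M⁻¹, k = 368 M⁻¹ s⁻¹)
    second complex → free enzyme + target (k = 0.924 s⁻¹)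
    starting material + protic impurity → quenched substrate (k = 0.658 M⁻¹ s⁻¹)
    starting material + first complex → spent catalyst (k = 0.0215 M⁻¹ s⁻¹)

- In red at 50.0 min, quenched substrate stands at 30.0 %, the impurity's fraction of the charge. Left until 500 min, ten times as long, red gives 69.9 %, against a usable share of 70.0 %. Now take amber with its starting material cut to 0.025 M. The impurity is then 1.20 equiv against the starting material, so the balance gives −20.0 %, a negative share. That is no amount of target: the usable share has lost its meaning in this flask, where starting material is charged below the impurity. At 50.0 min that flask holds 95.3 % as quenched substrate, keeps 20.6 % of its protic impurity, and gives 4.75 % of target.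

The readings were computed for an exercise, and the scatter is random.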